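**Retrosynthetic overview**
- The last step is one hydrogenolysis that removes five benzyl ethers and one benzyl carbonate.
- Ring C of the flavanone is closed last, by acylation that forms C4–C4a. The strategy rests on ring A: it is a phloroglucinol ring whose two carbons ortho to O1 (C4a and C8) are equivalent before closure and are activated by O5 and O7, and the C4 ketone sits on C4a.
- The C2–O1 bond comes from Mitsunobu inversion of an (R)-benzylic homoallylic alcohol with 3,5-bis(benzyloxy)phenol. The carboxyl carbon is carried as a terminal alkene through this step, so that no acidic α-hydrogens are present, and is unmasked afterwards by oxidative cleavage.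
- The carbinol stereocentre comes from Brown allylboration of a biaryl aldehyde whose O4' carries an acyl-type group (benzyl carbonate).
- The C3'–C8 biaryl bond comes from Suzuki coupling of 8-iodo-tri-O-benzylapigenin with a formylaryl boronate. Ring order: flavone rings (from apigenin) and ring B preformed, ring A brought in as the phenol, ring C closed last.

Key step: step 11

Remark: unprimed locants are those of the flavanone core and primed ones those of its ring B; "Fl" is the 5,7-bis(benzyloxy)-2-[4-(benzyloxy)phenyl]-4-oxo-4H-chromen-8-yl group (tri-O-benzylapigenin-8-yl).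
Assumption: the allylborane made from (−)-α-pinene is taken to add to the Re face of the biaryl aldehyde, as it does with benzaldehyde.

**Route**

Step 1
Reactants: 1 apigenin
Product: 2 5,7-bis(benzyloxy)-2-[4-(benzyloxy)phenyl]-4H-chromen-4-one (tri-O-benzylapigenin)
Conditions: BnBr (4.5 equiv), K2CO3 (6 equiv), DMF, 80 °C
Reagents that add atoms: benzyl bromide, BrCc1ccccc1
Why: Williamson etherification with excess reagent and heat should cap all three phenols, the chelated 5-OH included, which is needed because a free 5-OH would steer the later iodination to C6.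

Step 2
Reactants: 2 tri-O-benzylapigenin
Product: 3 5,7-bis(benzyloxy)-2-[4-(benzyloxy)phenyl]-8-iodo-4H-chromen-4-one (Fl–I)
Conditions: iodine (I2, 1.1 equiv), CF3CO2Ag (1.1 equiv), CH2Cl2, 0 °C to rt, dark
Reagents that add atoms: iodine, II
Why: Silver-assisted electrophilic aromatic iodination; 5,7-dialkoxyflavones are known to take the electrophile at C8, while ring B and the benzyl groups are far less nucleophilic.

Step 3
Reactants: 4 3-bromo-4-hydroxybenzaldehyde
Product: 5 3-bromo-4-(methoxymethoxy)benzaldehyde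
Conditions: MOMCl, iPr2NEt, CH2Cl2, 0 °C to rt
Reagents that add atoms: chloromethyl methyl ether, COCCl
Why: O-alkylation of the acidic phenol gives a MOM acetal that tolerates the two basic palladium steps and is removed later by dilute acid.

Step 4
Reactants: 5 3-bromo-4-(methoxymethoxy)benzaldehyde
Product: 6 4-(methoxymethoxy)-3-(4,4,5,5-tetramethyl-1,3,2-dioxaborolan-2-yl)benzaldehyde
Conditions: B2pin2, Pd(dppf)Cl2 (3 mol %), KOAc, 1,4-dioxane, 90 °C
Reagents that add atoms: bis(pinacolato)diboron, CC1(C)OB(OC1(C)C)B1OC(C)(C)C(C)(C)O1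
Why: Miyaura borylation of the aryl bromide, which tolerates the aldehyde and the acetal under the weak acetate base.

Step 5
Reactants: 3 Fl–I; 6 4-(methoxymethoxy)-3-(pinacolboryl)benzaldehyde
Product: 8 3-Fl-4-hydroxybenzaldehyde, via MOM-protected biaryl aldehyde 7 (not isolated)
Conditions: Pd(OAc)2 (5 mol %), SPhos (10 mol %), K3PO4, 1,4-dioxane–H2O, 90 °C; then aq. HCl (excess), 45 °C
Reagents that add atoms: none
Why: Suzuki–Miyaura coupling, precedented for 8-iodoflavones with ortho-alkoxyarylboronates and helped by the bulky biaryl phosphine in forming the tri-ortho-substituted biaryl; acidifying the same flask should hydrolyse the aryl MOM acetal and leave the benzyl ethers and the aldehyde intact.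

Step 6
Reactants: 8 3-Fl-4-hydroxybenzaldehyde
Product: 9 benzyl 2-Fl-4-formylphenyl carbonate
Conditions: CbzCl, Et3N, DMAP (cat.), CH2Cl2, 0 °C
Reagents that add atoms: benzyl chloroformate, O=C(Cl)OCc1ccccc1
Why: O-acylation of the phenol to an aryl benzyl carbonate turns the oxygen para to the future benzylic centre from a donor into an acceptor (against ionisation in steps 8 and 11), and the group falls in the final hydrogenolysis together with the benzyl ethers.

Step 7
Reactants: 9 benzyl 2-Fl-4-formylphenyl carbonate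
Product: 10 benzyl 2-Fl-4-[(1R)-1-hydroxybut-3-en-1-yl]phenyl carbonate
Conditions: (+)-Ipc2B(allyl) (from (−)-α-pinene, 1.5 equiv), Et2O–THF, −78 °C; then pH 7 phosphate buffer, 30% H2O2, 0 °C to rt
Reagents that add atoms: (+)-B-allyldiisopinocampheylborane, C=CCB([C@H]1C[C@H]2C[C@@H]([C@@H]1C)C2(C)C)[C@H]1C[C@H]2C[C@@H]([C@@H]1C)C2(C)C
Why: Brown asymmetric allylboration through a chair Zimmerman–Traxler transition state; the reagent from (−)-α-pinene delivers allyl to the Re face of aryl aldehydes and so should set the (R)-carbinol, and the buffered peroxide work-up spares the carbonate.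

Step 8
Reactants: 10 (R)-homoallylic alcohol; 11 3,5-bis(benzyloxy)phenol
Product: 12 benzyl 2-Fl-4-{(1S)-1-[3,5-bis(benzyloxy)phenoxy]but-3-en-1-yl}phenyl carbonate
Conditions: PPh3, DIAD, toluene, 0 °C to rt
Reagents that add atoms: none
Why: Mitsunobu etherification by SN2 displacement of the alkoxyphosphonium ion, inverting the (R)-carbinol to the (S)-aryl ether that becomes C2; the allyl group in place of an ester avoids elimination through acidic α-hydrogens, and the carbonate on O4' disfavours ion-pair racemisation.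

Step 9
Reactants: 12 (S)-aryl ether alkene
Product: 13 benzyl 2-Fl-4-{(1S)-1-[3,5-bis(benzyloxy)phenoxy]-3-oxopropyl}phenyl carbonate
Conditions: K2OsO4·2H2O (2 mol %), NaIO4, 2,6-lutidine, 1,4-dioxane–H2O, rt; crude product used directly
Reagents that add atoms: sodium periodate, [Na+].[O-]I(=O)(=O)=O
Why: Lemieux–Johnson cleavage (osmium-catalysed dihydroxylation, periodate glycol fission) should act on the monosubstituted alkene far faster than on the electron-poor conjugated C2=C3 bond of the flavone; the β-aryloxy aldehyde is not chromatographed, to avoid β-elimination.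

Step 10
Reactants: 13 (S)-β-aryloxy aldehyde
Product: 14 (3S)-3-[3,5-bis(benzyloxy)phenoxy]-3-[4-(benzyloxycarbonyloxy)-3-Fl-phenyl]propanoic acid
Conditions: NaClO2, NaH2PO4, 2-methyl-2-butene (large excess), t-BuOH–THF–H2O, 0 °C to rt
Reagents that add atoms: sodium chlorite, [Na+].[O-]Cl=O
Why: Pinnick (Lindgren–Kraus) oxidation converts the aldehyde to the acid at buffered, mildly acidic pH without touching the stereocentre, the excess alkene keeping hypochlorous acid away from the electron-rich ring.

Step 11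
Reactants: 14 (3S)-3-aryl-3-[3,5-bis(benzyloxy)phenoxy]propanoic acid
Product: 16 (2S)-5,7-bis(benzyloxy)-2-[4-(benzyloxycarbonyloxy)-3-Fl-phenyl]chroman-4-one, via acid chloride 15 (not isolated)
Conditions: 1-chloro-N,N,2-trimethylprop-1-en-1-amine (1.3 equiv), CH2Cl2, 0 °C to rt; then SnCl4 (3 equiv), CH2Cl2 (0.01 M), −78 to −40 °C; cold aq. NaHCO3 quench
Reagents that add atoms: 1-chloro-N,N,2-trimethylprop-1-en-1-amine (Ghosez reagent), CC(C)=C(Cl)N(C)C (supplies only the chlorine of intermediate 15)
Why: The chloroenamine makes acid chloride 15 under neutral conditions, and SnCl4 ionises it to an acylium ion held by the O1–C2–C3 tether over the ring carbon ortho to the ether oxygen and para to a benzyloxy group; attack gives an arenium ion that loses a proton to the aryl ketone. This is an intramolecular Friedel–Crafts acylation of a 3-aryloxypropanoyl chloride, the standard entry to chroman-4-ones, also used on enantioenriched 2-substituted cases. Ring C closes as a six-membered ring by electrophilic aromatic substitution, forming C4–C4a with the arene bond C4a–C8a inside the new ring. No stereocentre is formed: C2 was set in steps 7 and 8 and takes no part in the bond changes. Regioselectivity follows from symmetry, since the two carbons ortho to O1 are equivalent and the third free position is out of reach of the three-atom tether; chemoselectivity follows from intramolecularity at high dilution, the other arenes being deactivated by the SnCl4-bound flavone carbonyl or the carbonate. Configuration is kept only if acylation outruns ionisation of the benzylic C2–O1 bond, which the carbonate on O4' and the meta flavonyl group disfavour while the very nucleophilic ring allows −78 °C.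

Step 12
Reactants: 16 protected biflavonoid
Product: 17 (2S)-5,7-dihydroxy-2-[4-hydroxy-3-(apigenin-8-yl)phenyl]chroman-4-one (target)
Conditions: H2 (1 atm), 10% Pd/C, THF–MeOH, rt
Reagents that add atoms: none
Why: Catalytic hydrogenolysis should cleave the five aryl benzyl ethers and the benzyl carbonate (with loss of CO2) in one neutral operation that leaves the flavone C2=C3 bond, both carbonyl groups and the base-sensitive C2 stereocentre untouched.

**Compound list**
1 | apigenin | O=c1cc(-c2ccc(O)cc2)oc2cc(O)cc(O)c12 | starting material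
2 | 5,7-bis(benzyloxy)-2-[4-(benzyloxy)phenyl]-4H-chromen-4-one | O=c1cc(-c2ccc(OCc3ccccc3)cc2)oc2cc(OCc3ccccc3)cc(OCc3ccccc3)c12 | intermediate
3 | 5,7-bis(benzyloxy)-2-[4-(benzyloxy)phenyl]-8-iodo-4H-chromen-4-one | O=c1cc(-c2ccc(OCc3ccccc3)cc2)oc2c(I)c(OCc3ccccc3)cc(OCc3ccccc3)c12 | intermediate
4 | 3-bromo-4-hydroxybenzaldehyde | O=Cc1ccc(O)c(Br)c1 | starting material
5 | 3-bromo-4-(methoxymethoxy)benzaldehyde | O=Cc1ccc(OCOC)c(Br)c1 | intermediate
6 | 4-(methoxymethoxy)-3-(4,4,5,5-tetramethyl-1,3,2-dioxaborolan-2-yl)benzaldehyde | O=Cc1ccc(OCOC)c(B2OC(C)(C)C(C)(C)O2)c1 | intermediate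
7 | 3-Fl-4-(methoxymethoxy)benzaldehyde | O=Cc1ccc(OCOC)c(-c2c(OCc3ccccc3)cc(OCc3ccccc3)c3c(=O)cc(-c4ccc(OCc5ccccc5)cc4)oc23)c1 | intermediate (not isolated)
8 | 3-Fl-4-hydroxybenzaldehyde | O=Cc1ccc(O)c(-c2c(OCc3ccccc3)cc(OCc3ccccc3)c3c(=O)cc(-c4ccc(OCc5ccccc5)cc4)oc23)c1 | intermediate
9 | benzyl 2-Fl-4-formylphenyl carbonate | O=Cc1ccc(OC(=O)OCc2ccccc2)c(-c2c(OCc3ccccc3)cc(OCc3ccccc3)c3c(=O)cc(-c4ccc(OCc5ccccc5)cc4)oc23)c1 | intermediate
10 | benzyl 2-Fl-4-[(1R)-1-hydroxybut-3-en-1-yl]phenyl carbonate | C=CC[C@H](c1ccc(OC(=O)OCc2ccccc2)c(-c2c(OCc3ccccc3)cc(OCc3ccccc3)c3c(=O)cc(-c4ccc(OCc5ccccc5)cc4)oc23)c1)O | intermediate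
11 | 3,5-bis(benzyloxy)phenol | Oc1cc(OCc2ccccc2)cc(OCc2ccccc2)c1 | starting material
12 | benzyl 2-Fl-4-{(1S)-1-[3,5-bis(benzyloxy)phenoxy]but-3-en-1-yl}phenyl carbonate | C=CC[C@@H](c1ccc(OC(=O)OCc2ccccc2)c(-c2c(OCc3ccccc3)cc(OCc3ccccc3)c3c(=O)cc(-c4ccc(OCc5ccccc5)cc4)oc23)c1)Oc1cc(OCc2ccccc2)cc(OCc2ccccc2)c1 | intermediate
13 | benzyl 2-Fl-4-{(1S)-1-[3,5-bis(benzyloxy)phenoxy]-3-oxopropyl}phenyl carbonate | O=CC[C@@H](c1ccc(OC(=O)OCc2ccccc2)c(-c2c(OCc3ccccc3)cc(OCc3ccccc3)c3c(=O)cc(-c4ccc(OCc5ccccc5)cc4)oc23)c1)Oc1cc(OCc2ccccc2)cc(OCc2ccccc2)c1 | intermediate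
14 | (3S)-3-[3,5-bis(benzyloxy)phenoxy]-3-[4-(benzyloxycarbonyloxy)-3-Fl-phenyl]propanoic acid | OC(=O)C[C@@H](c1ccc(OC(=O)OCc2ccccc2)c(-c2c(OCc3ccccc3)cc(OCc3ccccc3)c3c(=O)cc(-c4ccc(OCc5ccccc5)cc4)oc23)c1)Oc1cc(OCc2ccccc2)cc(OCc2ccccc2)c1 | intermediate (key-step precursor)
15 | (3S)-3-[3,5-bis(benzyloxy)phenoxy]-3-[4-(benzyloxycarbonyloxy)-3-Fl-phenyl]propanoyl chloride | ClC(=O)C[C@@H](c1ccc(OC(=O)OCc2ccccc2)c(-c2c(OCc3ccccc3)cc(OCc3ccccc3)c3c(=O)cc(-c4ccc(OCc5ccccc5)cc4)oc23)c1)Oc1cc(OCc2ccccc2)cc(OCc2ccccc2)c1 | intermediate (not isolated)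
16 | (2S)-5,7-bis(benzyloxy)-2-[4-(benzyloxycarbonyloxy)-3-Fl-phenyl]chroman-4-one | O=C1C[C@@H](c2ccc(OC(=O)OCc3ccccc3)c(-c3c(OCc4ccccc4)cc(OCc4ccccc4)c4c(=O)cc(-c5ccc(OCc6ccccc6)cc5)oc34)c2)Oc2cc(OCc3ccccc3)cc(OCc3ccccc3)c21 | intermediate (key-step product)
17 | (2S)-5,7-dihydroxy-2-{4-hydroxy-3-[5,7-dihydroxy-2-(4-hydroxyphenyl)-4-oxo-4H-chromen-8-yl]phenyl}chroman-4-one | O=C1C[C@@H](c2ccc(O)c(-c3c(O)cc(O)c4c(=O)cc(-c5ccc(O)cc5)oc34)c2)Oc2cc(O)cc(O)c21 | target

**Step count**
Total: 12 steps. Longest linear sequence: 10 steps (steps 1, 2, 5 to 12; the branch through steps 3 and 4 is equally long).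

**Steps most likely to fail**

1. Step 11. The Lewis acid may ionise the benzylic C2–O1 bond (loss of configuration or of the phenol) or cleave benzyl ethers before acylation is complete. The fallback closes ring C through the O1–C2 bond with no Lewis acid. It sets out from aldehyde 9. Knoevenagel condensation (piperidinium acetate cat., toluene, 4 Å sieves) with tert-butyl 3-[2,4-bis(benzyloxy)-6-hydroxyphenyl]-3-oxopropanoate F1 would give the alkylidene β-keto ester F2. F1 would be prepared by Claisen condensation of methyl 2,4-bis(benzyloxy)-6-hydroxybenzoate with excess lithium enolate of tert-butyl acetate. Enantioselective intramolecular oxa-Michael addition under a cinchona-derived bifunctional thiourea (the pseudoenantiomer chosen for the 2S series) would give the tert-butyl (2S)-flavanone-3-carboxylate F3. TsOH in toluene at 80 °C would then remove the ester with decarboxylation, and the route is rejoined at 16.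

2. Step 8. The activated benzylic alcohol may lose configuration through ion-pair leakage, eliminate to the aryl diene, or alkylate the phenol on carbon. The fallback makes the ether with retention, so that the stereocentre is never an electrophile. It sets out from aldehyde 9. Allylboration with the enantiomeric reagent, (−)-Ipc2B(allyl) from (+)-α-pinene, would give benzyl 2-Fl-4-[(1S)-1-hydroxybut-3-en-1-yl]phenyl carbonate F4. Copper-catalysed oxidative O-arylation of the Chan–Lam type (Cu(OAc)2·H2O cat., DMAP, 4 Å sieves, O2, CH2Cl2, rt) with potassium [3,5-bis(benzyloxy)phenyl]trifluoroborate F5 would form the aryl–oxygen bond. F5 would come from the commercial boronic acid and KHF2. The route is rejoined at 12.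

3. Step 5. The coupling to a tri-ortho-substituted biaryl may stall through slow transmetalation and protodeboronation of the ortho-oxygenated boronate. The fallback exchanges the roles of the partners. It sets out from iodide 3, which would be borylated (B2pin2, Pd(dppf)Cl2, KOAc, DMSO, 80 °C) to 5,7-bis(benzyloxy)-2-[4-(benzyloxy)phenyl]-8-(4,4,5,5-tetramethyl-1,3,2-dioxaborolan-2-yl)-4H-chromen-4-one F6. F6 would be coupled with bromide 5 (Pd(OAc)2, SPhos, K3PO4, dioxane–H2O), followed by the same acid treatment, and the route is rejoined at 8.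

**Further compounds**
F1 | step 11 | tert-butyl 3-[2,4-bis(benzyloxy)-6-hydroxyphenyl]-3-oxopropanoate | CC(C)(C)OC(=O)CC(=O)c1c(O)cc(OCc2ccccc2)cc1OCc1ccccc1
F2 | step 11 | tert-butyl 2-[2,4-bis(benzyloxy)-6-hydroxybenzoyl]-3-[4-(benzyloxycarbonyloxy)-3-Fl-phenyl]prop-2-enoate (alkene isomers) | CC(C)(C)OC(=O)C(=Cc1ccc(OC(=O)OCc2ccccc2)c(-c2c(OCc3ccccc3)cc(OCc3ccccc3)c3c(=O)cc(-c4ccc(OCc5ccccc5)cc4)oc23)c1)C(=O)c1c(O)cc(OCc2ccccc2)cc1OCc1ccccc1
F3 | step 11 | tert-butyl (2S)-5,7-bis(benzyloxy)-2-[4-(benzyloxycarbonyloxy)-3-Fl-phenyl]-4-oxochromane-3-carboxylate (C3 epimers) | CC(C)(C)OC(=O)C1C(=O)c2c(OCc3ccccc3)cc(OCc3ccccc3)cc2O[C@@H]1c1ccc(OC(=O)OCc2ccccc2)c(-c2c(OCc3ccccc3)cc(OCc3ccccc3)c3c(=O)cc(-c4ccc(OCc5ccccc5)cc4)oc23)c1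
F4 | step 8 | benzyl 2-Fl-4-[(1S)-1-hydroxybut-3-en-1-yl]phenyl carbonate | C=CC[C@@H](c1ccc(OC(=O)OCc2ccccc2)c(-c2c(OCc3ccccc3)cc(OCc3ccccc3)c3c(=O)cc(-c4ccc(OCc5ccccc5)cc4)oc23)c1)O
F5 | step 8 | potassium [3,5-bis(benzyloxy)phenyl]trifluoroborate | [K+].F[B-](F)(F)c1cc(OCc2ccccc2)cc(OCc2ccccc2)c1
F6 | step 5 | 5,7-bis(benzyloxy)-2-[4-(benzyloxy)phenyl]-8-(4,4,5,5-tetramethyl-1,3,2-dioxaborolan-2-yl)-4H-chromen-4-one | O=c1cc(-c2ccc(OCc3ccccc3)cc2)oc2c(B3OC(C)(C)C(C)(C)O3)c(OCc3ccccc3)cc(OCc3ccccc3)c12
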